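## Retrosynthetic overview

1. The last step is a neutral global O-debenzylation. The epoxide and the C3 stereocentre are already in place by then.
2. The key disconnection is C3–C1'. A nickel-catalysed enantioconvergent Negishi arylation joins a racemic 3-bromochroman-4-one (rings A and C) to a ring B arylzinc that already carries the (R)-epoxide, and sets (3S).
3. Ring B comes from 4-bromophenol by ortho-C-prenylation, ortho-formylation and Dakin oxidation to the catechol, benzylation, then Shi epoxidation, which forms the oxirane ring and sets (R).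
4. Ring A comes from resorcinol. An iridium-catalysed C5–H borylation and oxidation installs the third oxygen, and Friedel–Crafts acylation with 3-chloropropanoic acid followed by oxa-cyclisation closes ring C.
5. Ring order: ring A (preformed arene), then ring C; separately ring B (preformed arene), then the oxirane; the two halves are then joined.

Assumption: the target is read from the SMILES as the (3S)-isoflavanone with a (2R)-oxirane. In step 11 the (4S,5R) pybox antipode is taken to give (3S); this sense of induction is untested on this substrate class, and the mirror-image ligand is used if the first run shows it reversed.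

## Route

Step 1
Reactants: 1 resorcinol (benzene-1,3-diol)
Product: 2 1,3-bis(tert-butyldimethylsilyloxy)benzene
Conditions: TBSCl (2.2 equiv), imidazole (4.5 equiv), DMF, rt, 12 h
Reagents that add atoms: tert-butyldimethylsilyl chloride, CC(C)(C)[Si](C)(C)Cl
Why: Standard imidazole-promoted silylation of both phenols; the bulky silyl ethers mask the OH groups and block C2, C4 and C6 sterically for the next step.

Step 2
Reactants: 2 1,3-bis(tert-butyldimethylsilyloxy)benzene
Product: 4 3,5-bis(tert-butyldimethylsilyloxy)phenol, via aryl pinacol boronate 3 (not isolated)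
Conditions: [Ir(OMe)(cod)]2 (1.5 mol%), 4,4'-di-tert-butyl-2,2'-bipyridine (3 mol%), B2pin2 (1.0 equiv), THF, 80 °C, 16 h; then Oxone (2KHSO5·KHSO4·K2SO4), acetone/H2O, rt, 15 min
Reagents that add atoms: potassium peroxymonosulfate (active part of Oxone), [K+].OOS(=O)(=O)[O-]
Why: Sterically controlled iridium-catalysed aromatic C–H borylation occurs only at C5, the one C–H with no ortho substituent, and the boronate is oxidised in the same pot (boron-to-oxygen 1,2-shift) to the phenol.

Step 3
Reactants: 4 3,5-bis(tert-butyldimethylsilyloxy)phenol; 5 3-chloropropanoic acid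
Product: 8 5,7-dihydroxychroman-4-one, via phloroglucinol 6 (not isolated), via 3-chloro-1-(2,4,6-trihydroxyphenyl)propan-1-one 7 (not isolated)
Conditions: TfOH (neat), 80 °C, 2 h; then 2 M aq NaOH, 0 °C to rt, 2 h; aq HCl to pH 3
Reagents that add atoms: none
Why: TfOH strips the silyl ethers and drives Friedel–Crafts acylation of the symmetrical phloroglucinol (only one regioisomer is possible), and NaOH then closes ring C by intramolecular O-alkylation (6-exo-tet Williamson-type cyclisation).

Step 4
Reactants: 8 5,7-dihydroxychroman-4-one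
Product: 9 5,7-bis(benzyloxy)chroman-4-one
Conditions: BnBr (2.4 equiv), K2CO3 (3 equiv), DMF, 60 °C, 6 h
Reagents that add atoms: benzyl bromide, BrCc1ccccc1
Why: Williamson etherification; heating in DMF overcomes the hydrogen bond that holds the 5-OH to the carbonyl.

Step 5
Reactants: 9 5,7-bis(benzyloxy)chroman-4-one
Product: 11 racemic 5,7-bis(benzyloxy)-3-bromochroman-4-one, via silyl enol ether 10 (not isolated)
Conditions: TMSOTf (1.3 equiv), Et3N (1.6 equiv), CH2Cl2, 0 °C, 1 h; then NBS (1.05 equiv), THF, −78 °C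
Reagents that add atoms: N-bromosuccinimide, O=C1CCC(=O)N1Br
Why: Soft enolisation and electrophilic bromination of the silyl enol ether give α-bromination only and spare the electron-rich ring A; the C3 centre is left racemic because step 11 erases it.

Step 6
Reactants: 12 4-bromophenol; 13 1-bromo-3-methylbut-2-ene (prenyl bromide)
Product: 14 4-bromo-2-(3-methylbut-2-en-1-yl)phenol
Conditions: NaH (1.1 equiv), toluene, 0 °C; then 13 (1.1 equiv), rt, 18 h
Reagents that add atoms: none
Why: Ortho-selective C-alkylation of a sodium phenoxide in a non-polar solvent, where the tight ion pair delivers the allylic bromide to the ortho carbon and the para position is blocked by bromine.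

Step 7
Reactants: 14 4-bromo-2-(3-methylbut-2-en-1-yl)phenol
Product: 15 5-bromo-2-hydroxy-3-(3-methylbut-2-en-1-yl)benzaldehyde
Conditions: MgCl2 (1.5 equiv), Et3N (3.8 equiv), (CH2O)n (6.8 equiv), MeCN, reflux, 4 h; aq HCl work-up
Reagents that add atoms: paraformaldehyde (as formaldehyde), C=O
Why: Casnati–Skattebøl magnesium-mediated ortho-formylation attacks the only free ortho position of the phenol.

Step 8
Reactants: 15 5-bromo-2-hydroxy-3-(3-methylbut-2-en-1-yl)benzaldehyde
Product: 17 5-bromo-3-(3-methylbut-2-en-1-yl)benzene-1,2-diol, via aryl formate 16 (not isolated)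
Conditions: 30% aq H2O2 (1.2 equiv), NaOH (1.05 equiv), THF/H2O, 0 °C to rt, 1 h, argon; then aq HCl
Reagents that add atoms: hydrogen peroxide, OO
Why: Dakin oxidation, in which hydroperoxide adds to the aldehyde, the electron-rich aryl group migrates to oxygen and the formate is saponified in situ; the isolated trisubstituted alkene is inert to alkaline H2O2.

Step 9
Reactants: 17 5-bromo-3-(3-methylbut-2-en-1-yl)benzene-1,2-diol
Product: 18 1,2-bis(benzyloxy)-5-bromo-3-(3-methylbut-2-en-1-yl)benzene
Conditions: BnBr (2.3 equiv), K2CO3 (3 equiv), DMF, rt to 50 °C, argon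
Reagents that add atoms: benzyl bromide, BrCc1ccccc1
Why: Williamson etherification of both catechol hydroxyls, run under argon to avoid catechol oxidation.

Step 10
Reactants: 18 1,2-bis(benzyloxy)-5-bromo-3-(3-methylbut-2-en-1-yl)benzene
Product: 19 (3R)-3-{[2,3-bis(benzyloxy)-5-bromophenyl]methyl}-2,2-dimethyloxirane
Conditions: D-fructose-derived Shi ketone (1,2:4,5-di-O-isopropylidene-β-D-erythro-2,3-hexodiulo-2,6-pyranose, 30 mol%), Oxone (2KHSO5·KHSO4·K2SO4, 1.4 equiv KHSO5), K2CO3, Bu4NHSO4 (4 mol%), MeCN/dimethoxymethane/aq Na2B4O7 buffer, 0 °C, 3 h; recrystallise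
Reagents that add atoms: potassium peroxymonosulfate (active part of Oxone), [K+].OOS(=O)(=O)[O-]
Why: Shi asymmetric epoxidation, in which the chiral dioxirane attacks the trisubstituted alkene through the spiro transition state to give the (R)-epoxide (about 90% ee expected, raised by recrystallisation); benzyl ethers and the aryl bromide are inert.

Step 11
Reactants: 19 (3R)-3-{[2,3-bis(benzyloxy)-5-bromophenyl]methyl}-2,2-dimethyloxirane; 11 racemic 5,7-bis(benzyloxy)-3-bromochroman-4-one
Product: 22 (3S)-5,7-bis(benzyloxy)-3-{3,4-bis(benzyloxy)-5-[((2R)-3,3-dimethyloxiran-2-yl)methyl]phenyl}chroman-4-one, via aryllithium 20 (not isolated), via arylzinc iodide 21 (not isolated)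
Conditions: 19 (1.3 equiv), t-BuLi (2.6 equiv), THF, −78 °C, 15 min; ZnI2 (1.3 equiv), −78 to −30 °C; then 11 (1.0 equiv), NiCl2(dme) (5 mol%), 2,6-bis[(4S,5R)-4,5-diphenyl-4,5-dihydro-1,3-oxazol-2-yl]pyridine (6.5 mol%), DME/THF, −30 °C, 12 h; pH 7 phosphate buffer quench
Reagents that add atoms: none
Why: Proposed new method: a pybox-ligated monovalent arylnickel species abstracts bromine from either enantiomer of 11 to give a planar, ring-locked α-keto radical at C3, which is captured by the chiral divalent arylnickel complex and leaves by reductive elimination from trivalent nickel, so the ligand and not the substrate fixes (3S) while forming the C3–C1' bond, and the weakly basic arylzinc at −30 °C should neither enolise the product nor open the epoxide (two equivalents of t-BuLi destroy the t-BuBr that could otherwise enter the coupling); the closest known reaction is the nickel/pybox-catalysed stereoconvergent Negishi arylation of acyclic racemic α-bromo ketones with arylzinc iodides, which has not been shown for a cyclic β-aryloxy α-bromo ketone such as a 3-bromochroman-4-one.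

Step 12
Reactants: 22 (3S)-5,7-bis(benzyloxy)-3-{3,4-bis(benzyloxy)-5-[((2R)-3,3-dimethyloxiran-2-yl)methyl]phenyl}chroman-4-one
Product: 23 (3S)-3-{3,4-dihydroxy-5-[((2R)-3,3-dimethyloxiran-2-yl)methyl]phenyl}-5,7-dihydroxychroman-4-one (CNP0197974.1)
Conditions: H2 (1 atm), 10% Pd/C, EtOAc, rt, 2–4 h; filter through Celite, no acid, purify on Sephadex LH-20
Reagents that add atoms: none
Why: Heterogeneous hydrogenolysis of the four benzyl ethers under neutral conditions, which should leave the non-benzylic trisubstituted epoxide, the deactivated aryl ketone and the base-sensitive C3 stereocentre untouched.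

## Compound list

1 | resorcinol (benzene-1,3-diol) | Oc1cccc(O)c1 | starting material
2 | 1,3-bis(tert-butyldimethylsilyloxy)benzene | CC(C)(C)[Si](C)(C)Oc1cccc(O[Si](C)(C)C(C)(C)C)c1 | intermediate
3 | 2-[3,5-bis(tert-butyldimethylsilyloxy)phenyl]-4,4,5,5-tetramethyl-1,3,2-dioxaborolane | CC(C)(C)[Si](C)(C)Oc1cc(O[Si](C)(C)C(C)(C)C)cc(c1)B1OC(C)(C)C(C)(C)O1 | intermediate (not isolated)
4 | 3,5-bis(tert-butyldimethylsilyloxy)phenol | CC(C)(C)[Si](C)(C)Oc1cc(O)cc(O[Si](C)(C)C(C)(C)C)c1 | intermediate
5 | 3-chloropropanoic acid | OC(=O)CCCl | starting material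
6 | phloroglucinol (benzene-1,3,5-triol) | Oc1cc(O)cc(O)c1 | intermediate (not isolated)
7 | 3-chloro-1-(2,4,6-trihydroxyphenyl)propan-1-one | O=C(CCCl)c1c(O)cc(O)cc1O | intermediate (not isolated)
8 | 5,7-dihydroxychroman-4-one | O=C1CCOc2cc(O)cc(O)c12 | intermediate
9 | 5,7-bis(benzyloxy)chroman-4-one | O=C1CCOc2cc(OCc3ccccc3)cc(OCc3ccccc3)c12 | intermediate
10 | 5,7-bis(benzyloxy)-4-(trimethylsilyloxy)-2H-chromene | C[Si](C)(C)OC1=CCOc2cc(OCc3ccccc3)cc(OCc3ccccc3)c12 | intermediate (not isolated)
11 | racemic 5,7-bis(benzyloxy)-3-bromochroman-4-one | O=C1C(Br)COc2cc(OCc3ccccc3)cc(OCc3ccccc3)c12 | intermediate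
12 | 4-bromophenol | Oc1ccc(Br)cc1 | starting material
13 | 1-bromo-3-methylbut-2-ene (prenyl bromide) | CC(C)=CCBr | starting material
14 | 4-bromo-2-(3-methylbut-2-en-1-yl)phenol | CC(C)=CCc1cc(Br)ccc1O | intermediate
15 | 5-bromo-2-hydroxy-3-(3-methylbut-2-en-1-yl)benzaldehyde | CC(C)=CCc1cc(Br)cc(C=O)c1O | intermediate
16 | 5-bromo-2-hydroxy-3-(3-methylbut-2-en-1-yl)phenyl formate | CC(C)=CCc1cc(Br)cc(OC=O)c1O | intermediate (not isolated)
17 | 5-bromo-3-(3-methylbut-2-en-1-yl)benzene-1,2-diol | CC(C)=CCc1cc(Br)cc(O)c1O | intermediate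
18 | 1,2-bis(benzyloxy)-5-bromo-3-(3-methylbut-2-en-1-yl)benzene | CC(C)=CCc1cc(Br)cc(OCc2ccccc2)c1OCc1ccccc1 | intermediate
19 | (3R)-3-{[2,3-bis(benzyloxy)-5-bromophenyl]methyl}-2,2-dimethyloxirane | CC1(C)O[C@@H]1Cc1cc(Br)cc(OCc2ccccc2)c1OCc1ccccc1 | intermediate
20 | {3,4-bis(benzyloxy)-5-[((2R)-3,3-dimethyloxiran-2-yl)methyl]phenyl}lithium | CC1(C)O[C@@H]1Cc1cc([Li])cc(OCc2ccccc2)c1OCc1ccccc1 | intermediate (not isolated)
21 | {3,4-bis(benzyloxy)-5-[((2R)-3,3-dimethyloxiran-2-yl)methyl]phenyl}zinc iodide | CC1(C)O[C@@H]1Cc1cc([Zn]I)cc(OCc2ccccc2)c1OCc1ccccc1 | intermediate (not isolated)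
22 | (3S)-5,7-bis(benzyloxy)-3-{3,4-bis(benzyloxy)-5-[((2R)-3,3-dimethyloxiran-2-yl)methyl]phenyl}chroman-4-one | CC1(C)O[C@@H]1Cc1cc([C@H]2COc3cc(OCc4ccccc4)cc(OCc4ccccc4)c3C2=O)cc(OCc2ccccc2)c1OCc1ccccc1 | intermediate
23 | (3S)-3-{3,4-dihydroxy-5-[((2R)-3,3-dimethyloxiran-2-yl)methyl]phenyl}-5,7-dihydroxychroman-4-one | CC1(C)O[C@@H]1Cc1cc([C@H]2COc3cc(O)cc(O)c3C2=O)cc(O)c1O | target

## Step count and risks

Total step count: 12. Longest linear sequence: 7 (steps 6–10, then 11 and 12; the ring A/C branch, steps 1–5, then 11 and 12, is equally long).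

**Step 11 (the proposed new coupling).** The risks are low enantioselectivity on the cyclic substrate, reductive debromination or β-aryloxy elimination, and epoxide opening by zinc halide. The fallback uses known chemistry and sets out from ketone 9 and aryl bromide 19. A palladium-catalysed ketone α-arylation (Pd2(dba)3 as the zerovalent palladium source, XPhos, NaOt-Bu, toluene, 60 °C) joins the same C3–C1' bond with ring B as the electrophile. It gives 22 as a roughly 1:1 mixture with its C3 epimer, (3R)-5,7-bis(benzyloxy)-3-{3,4-bis(benzyloxy)-5-[((2R)-3,3-dimethyloxiran-2-yl)methyl]phenyl}chroman-4-one F1. The two are separated by preparative HPLC on a chiral stationary phase. The unwanted epimer is re-equilibrated with catalytic DBU in toluene at rt and separated again. The fallback comes back to the route at 22 and makes step 5 unnecessary.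

**Step 12 (global debenzylation).** The risk is that the epoxide is opened, either by hydrogenolysis or by the newly freed neighbouring 4'-OH on a slightly acidic catalyst, to a dihydrobenzofuran or chromanol. The fallback replaces benzyl by fluoride-labile silyl ethers and sets out from catechol 17 and chromanone 8.
- Catechol 17 is silylated (TBSCl, imidazole, DMF) to 1,2-bis(tert-butyldimethylsilyloxy)-5-bromo-3-(3-methylbut-2-en-1-yl)benzene F2.
- Shi epoxidation as in step 10 gives (3R)-3-{[2,3-bis(tert-butyldimethylsilyloxy)-5-bromophenyl]methyl}-2,2-dimethyloxirane F3.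
- Chromanone 8 with TBSOTf (3.3 equiv) and Et3N in CH2Cl2 gives 4,5,7-tris(tert-butyldimethylsilyloxy)-2H-chromene F4.
- NBS in THF at −78 °C converts this to racemic 3-bromo-5,7-bis(tert-butyldimethylsilyloxy)chroman-4-one F5.
- As in step 11, t-BuLi turns the epoxide into {3,4-bis(tert-butyldimethylsilyloxy)-5-[((2R)-3,3-dimethyloxiran-2-yl)methyl]phenyl}lithium F6, and ZnI2 turns that into {3,4-bis(tert-butyldimethylsilyloxy)-5-[((2R)-3,3-dimethyloxiran-2-yl)methyl]phenyl}zinc iodide F7.
- The nickel coupling with the bromo ketone gives (3S)-5,7-bis(tert-butyldimethylsilyloxy)-3-{3,4-bis(tert-butyldimethylsilyloxy)-5-[((2R)-3,3-dimethyloxiran-2-yl)methyl]phenyl}chroman-4-one F8.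
- Acetic-acid-buffered Bu4NF (1:1) in THF at 0 °C removes all four silyl groups without free phenoxide and comes back to the route at target 23.

**Step 6 (ortho-C-prenylation).** The risks are competing O-prenylation, double prenylation and chroman formation, which give modest yields. The fallback sets out from 4-bromophenol 12. Ortho-iodination (NIS, catalytic TsOH, MeCN) gives 4-bromo-2-iodophenol F9. A Stille coupling that is selective for the C–I bond (tributyl(3-methylbut-2-en-1-yl)stannane, Pd(PPh3)4 as the zerovalent palladium catalyst, DMF, 80 °C) then installs the linear prenyl group. The fallback comes back to the route at 14.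

## Further compounds

F1 | step 11 | (3R)-5,7-bis(benzyloxy)-3-{3,4-bis(benzyloxy)-5-[((2R)-3,3-dimethyloxiran-2-yl)methyl]phenyl}chroman-4-one | CC1(C)O[C@@H]1Cc1cc([C@@H]2COc3cc(OCc4ccccc4)cc(OCc4ccccc4)c3C2=O)cc(OCc2ccccc2)c1OCc1ccccc1
F2 | step 12 | 1,2-bis(tert-butyldimethylsilyloxy)-5-bromo-3-(3-methylbut-2-en-1-yl)benzene | CC(C)=CCc1cc(Br)cc(O[Si](C)(C)C(C)(C)C)c1O[Si](C)(C)C(C)(C)C
F3 | step 12 | (3R)-3-{[2,3-bis(tert-butyldimethylsilyloxy)-5-bromophenyl]methyl}-2,2-dimethyloxirane | CC1(C)O[C@@H]1Cc1cc(Br)cc(O[Si](C)(C)C(C)(C)C)c1O[Si](C)(C)C(C)(C)C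
F4 | step 12 | 4,5,7-tris(tert-butyldimethylsilyloxy)-2H-chromene | CC(C)(C)[Si](C)(C)OC1=CCOc2cc(O[Si](C)(C)C(C)(C)C)cc(O[Si](C)(C)C(C)(C)C)c12
F5 | step 12 | racemic 3-bromo-5,7-bis(tert-butyldimethylsilyloxy)chroman-4-one | O=C1C(Br)COc2cc(O[Si](C)(C)C(C)(C)C)cc(O[Si](C)(C)C(C)(C)C)c12
F6 | step 12 | {3,4-bis(tert-butyldimethylsilyloxy)-5-[((2R)-3,3-dimethyloxiran-2-yl)methyl]phenyl}lithium | CC1(C)O[C@@H]1Cc1cc([Li])cc(O[Si](C)(C)C(C)(C)C)c1O[Si](C)(C)C(C)(C)C
F7 | step 12 | {3,4-bis(tert-butyldimethylsilyloxy)-5-[((2R)-3,3-dimethyloxiran-2-yl)methyl]phenyl}zinc iodide | CC1(C)O[C@@H]1Cc1cc([Zn]I)cc(O[Si](C)(C)C(C)(C)C)c1O[Si](C)(C)C(C)(C)C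
F8 | step 12 | (3S)-5,7-bis(tert-butyldimethylsilyloxy)-3-{3,4-bis(tert-butyldimethylsilyloxy)-5-[((2R)-3,3-dimethyloxiran-2-yl)methyl]phenyl}chroman-4-one | CC1(C)O[C@@H]1Cc1cc([C@H]2COc3cc(O[Si](C)(C)C(C)(C)C)cc(O[Si](C)(C)C(C)(C)C)c3C2=O)cc(O[Si](C)(C)C(C)(C)C)c1O[Si](C)(C)C(C)(C)C
F9 | step 6 | 4-bromo-2-iodophenol | Oc1ccc(Br)cc1I
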